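**Strategy.** Ring B is disconnected at C6–C7 and C9–C10 (labdane numbering), which separates ring A (the β-cyclocitral carbons) from a seven-carbon allyl unit. The two pieces are first joined through a temporary C6–O–C9 ether, using an enantioenriched allylic alcohol. In one base-then-acid operation a [2,3]-Wittig shift, an anionic oxy-Cope rearrangement and a Prins closure turn this bis-allylic ether into the ring B diol: the ether oxygen becomes the C6 hydroxyl, the quaternary C10–C9 bond and the C6–C7 bond are made, and water caps C8. The step exploits the C6/C8 1,3-diol that flanks C7 and the allylic C5=C10/C6 array of ring A.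

Key step: step 5

Remark: labdane numbering (C1–C20) is used for all intermediates; in step 3 the (R)-catalyst is assumed to give the (R)-alcohol, and if it gives the (S)-alcohol the (S)-catalyst is used instead.
Remark: the [2,3]-Wittig shift of the allyl-stabilised carbanion in step 5 is assumed to place the C9 allyl group pseudo-equatorially and so give the (E)-alkene.

**Step 1**
Reactants: 1 β-cyclocitral
Product: 2 β-cyclogeraniol
Conditions: NaBH4, MeOH, 0 °C
Reagents that add atoms: none
Why: Borohydride 1,2-reduction of the hindered enal gives the primary allylic alcohol; no stereocenter is formed.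

**Step 2**
Reactants: 2 β-cyclogeraniol
Product: 3 β-cyclogeranyl bromide
Conditions: PBr3 (0.4 equiv), pyridine (cat.), Et2O, −10 → 0 °C; used crude
Reagents that add atoms: phosphorus tribromide, BrP(Br)Br
Why: Bromide displaces the bromophosphite of the primary allylic alcohol (SN2), and the labile bromide is carried on without purification.

**Step 3**
Reactants: 4 methacrolein
Product: 5 (3R)-2-methylhexa-1,5-dien-3-ol
Conditions: allylB(pin), (R)-TRIP (5 mol%), toluene, −30 °C
Reagents that add atoms: allylboronic acid pinacol ester, C=CCB1OC(C)(C)C(C)(C)O1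
Why: Chiral phosphoric acid-catalysed allylboration through a closed chair transition state, in which the catalyst selects the aldehyde face and sets the carbinol center that later becomes C9.

**Step 4**
Reactants: 5 (3R)-2-methylhexa-1,5-dien-3-ol; 3 β-cyclogeranyl bromide
Product: 6 (3R)-2-methylhexa-1,5-dien-3-yl (2,6,6-trimethylcyclohex-1-en-1-yl)methyl ether
Conditions: NaH, THF, 0 °C; then 3, Bu4NI (cat.), 0 → 25 °C
Reagents that add atoms: none
Why: Williamson ether synthesis (SN2 at the primary allylic bromide) leaves the carbinol center untouched, and the sodium alkoxide is kept cold and free of crown ether so that it should not undergo its own anionic oxy-Cope rearrangement.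

**Step 5**
Reactants: 6 bis-allylic ether
Product: 10 (5S,6S,8R,9R,10S)-14,15,16-trinorlabd-12-ene-6α,8α-diol, via lithium dienolate 7 (not isolated), via potassium enolate 8 (not isolated), via aldehyde 9 (not isolated)
Conditions: n-BuLi, THF, −78 → −20 °C; KOt-Bu, 18-crown-6, −20 → 45 °C; then 1 M H2SO4 (aq), 0 → 25 °C
Reagents that add atoms: water, O
Why: n-BuLi removes a proton from the primary allylic C6 of 6 and the α-oxy allyl anion undergoes a [2,3]-Wittig shift onto C7 through an envelope transition state (C9 allyl substituent pseudo-equatorial, ring A exo), which transfers the C9 configuration to C6 and gives the (E)-alkene 7. After exchange to potassium the 1,5-dien-3-olate undergoes an anionic oxy-Cope rearrangement through a chair in which the C6 oxide is equatorial, because the axial site clashes with the axial C10 methyl, so C9–C10 forms on one face of ring A and enolate 8 results. Acid then gives aldehyde 9, whose protonated carbonyl is attacked by the isopropenyl CH2 (C7) in a 6-endo cation–olefin (Prins) closure of ring B through a chair, and water traps the C8 cation. The closest known reaction types are the tandem [2,3]-Wittig/anionic oxy-Cope rearrangement of bis-allylic ethers and the acid-mediated cyclisation of unsaturated aldehydes to cyclohexane-1,3-diols. C10 and C9 are set by the chair oxy-Cope (E alkene, C10 methyl axial), C5 by acid equilibration of the aldehyde epimers before the trans-fused chair–chair closure, C6 by the equatorial carbonyl oxygen and C8 by equatorial water attack anti to the axial C10 methyl. The step needs metalation at C6 rather than C9 and E geometry, which the primary versus tertiary C–H and the exo, pseudo-equatorial envelope are expected to secure.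

**Step 6**
Reactants: 10 diol
Product: 11 6α,8α-bis(triethylsilyloxy)-14,15,16-trinorlabd-12-ene
Conditions: Et3SiOTf, 2,6-lutidine, CH2Cl2, −78 → 0 °C
Reagents that add atoms: triethylsilyl trifluoromethanesulfonate, CC[Si](CC)(CC)OS(=O)(=O)C(F)(F)F
Why: Silyl triflate silylation caps the secondary and the tertiary hydroxyl, so that the C12 aldehyde made next cannot close a lactol onto the C8 oxygen.

**Step 7**
Reactants: 11 bis-silyl ether
Product: 12 6α,8α-bis(triethylsilyloxy)-13,14,15,16-tetranorlabdan-12-al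
Conditions: O3, CH2Cl2, −78 °C; then PPh3, −78 → 25 °C
Reagents that add atoms: ozone, [O-][O+]=O
Why: Ozonolysis with reductive work-up cleaves the only C=C bond and gives the C12 aldehyde.

**Step 8**
Reactants: 12 aldehyde
Product: 13 (12Z)-13-iodo-6α,8α-bis(triethylsilyloxy)-14,15-dinorlabd-12-ene
Conditions: [Ph3PCH2CH3]I, n-BuLi, THF, 25 °C; I2, −78 °C; NaN(SiMe3)2, −20 °C; then 12, −78 → −20 °C
Reagents that add atoms: ethyltriphenylphosphonium iodide, CC[P+](c1ccccc1)(c1ccccc1)c1ccccc1.[I-]; iodine, II
Why: Stork–Zhao–Wittig olefination with the α-iodoethylidene ylide should give the (Z)-2-iodoalkene by kinetic cis-oxaphosphetane formation, placing iodine cis to C11.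

**Step 9**
Reactants: 13 (Z)-vinyl iodide
Product: 14 (12Z)-6α,8α-bis(triethylsilyloxy)labda-12,14-diene
Conditions: CH2=CHSnBu3, Pd(PPh3)4 (5 mol%), CuI (10 mol%), DMF, 40 °C
Reagents that add atoms: tributyl(vinyl)stannane, C=C[Sn](CCCC)(CCCC)CCCC
Why: Stille cross-coupling proceeds with retention at the vinyl iodide, so the vinyl group ends cis to C11 and the 12Z diene is formed.

**Step 10**
Reactants: 14 bis-silyl diene
Product: 15 (12Z)-labda-12,14-diene-6α,8α-diol
Conditions: Bu4NF, THF, 25 → 50 °C
Reagents that add atoms: none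
Why: Fluoride desilylation under basic conditions frees both hydroxyls without exposing the acid-sensitive hydroxy diene to acid.

**Step 11**
Reactants: 15 diene diol; 16 angelic acid
Product: 17 (12Z)-8α-hydroxylabda-12,14-dien-6α-yl angelate (target)
Conditions: 16, 2,4,6-Cl3C6H2COCl, Et3N, toluene, 25 °C; then 15, 80 °C
Reagents that add atoms: none
Why: Yamaguchi esterification through the mixed anhydride, run without a nucleophilic amine catalyst so that the (Z)-enoate should not isomerise, acylates the secondary C6 hydroxyl and leaves the tertiary C8 hydroxyl free.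

**Compound list**
1 | β-cyclocitral (2,6,6-trimethylcyclohex-1-ene-1-carbaldehyde) | CC1=C(C=O)C(C)(C)CCC1 | starting material
2 | β-cyclogeraniol ((2,6,6-trimethylcyclohex-1-en-1-yl)methanol) | CC1=C(CO)C(C)(C)CCC1 | intermediate
3 | β-cyclogeranyl bromide (2-(bromomethyl)-1,3,3-trimethylcyclohex-1-ene) | CC1=C(CBr)C(C)(C)CCC1 | intermediate
4 | methacrolein (2-methylprop-2-enal) | CC(=C)C=O | starting material
5 | (3R)-2-methylhexa-1,5-dien-3-ol | C=CC[C@@H](O)C(C)=C | intermediate
6 | (3R)-2-methylhexa-1,5-dien-3-yl (2,6,6-trimethylcyclohex-1-en-1-yl)methyl ether | C=CC[C@@H](OCC1=C(C)CCCC1(C)C)C(C)=C | intermediate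
7 | lithium (1S,3E)-3-methyl-1-(2,6,6-trimethylcyclohex-1-en-1-yl)hepta-3,6-dien-1-olate | [Li+].[O-][C@H](C1=C(C)CCCC1(C)C)C/C(C)=C/CC=C | intermediate
8 | potassium enolate of aldehyde 9 (C5=C6 enolate, oxygen cis to C4) | C=CC[C@@H](C(C)=C)[C@@]1(C)CCCC(C)(C)/C1=C\[O-].[K+] | intermediate
9 | (1S,2R)-2-[(3S)-2-methylhexa-1,5-dien-3-yl]-2,6,6-trimethylcyclohexane-1-carbaldehyde (formyl group trans to the dienyl chain) | C=CC[C@@H](C(C)=C)[C@@]1(C)CCCC(C)(C)[C@@H]1C=O | intermediate
10 | (5S,6S,8R,9R,10S)-14,15,16-trinorlabd-12-ene-6α,8α-diol [(1R,2R,4S,4aS,8aS)-2,5,5,8a-tetramethyl-1-(prop-2-en-1-yl)decahydronaphthalene-2,4-diol] | C=CC[C@@H]1[C@@]2(C)CCCC(C)(C)[C@@H]2[C@@H](O)C[C@@]1(C)O | intermediate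
11 | 6α,8α-bis(triethylsilyloxy)-14,15,16-trinorlabd-12-ene | C=CC[C@@H]1[C@@]2(C)CCCC(C)(C)[C@@H]2[C@@H](O[Si](CC)(CC)CC)C[C@@]1(C)O[Si](CC)(CC)CC | intermediate
12 | 6α,8α-bis(triethylsilyloxy)-13,14,15,16-tetranorlabdan-12-al | O=CC[C@@H]1[C@@]2(C)CCCC(C)(C)[C@@H]2[C@@H](O[Si](CC)(CC)CC)C[C@@]1(C)O[Si](CC)(CC)CC | intermediate
13 | (12Z)-13-iodo-6α,8α-bis(triethylsilyloxy)-14,15-dinorlabd-12-ene | C/C(I)=C/C[C@@H]1[C@@]2(C)CCCC(C)(C)[C@@H]2[C@@H](O[Si](CC)(CC)CC)C[C@@]1(C)O[Si](CC)(CC)CC | intermediate
14 | (12Z)-6α,8α-bis(triethylsilyloxy)labda-12,14-diene | C=C/C(C)=C\C[C@@H]1[C@@]2(C)CCCC(C)(C)[C@@H]2[C@@H](O[Si](CC)(CC)CC)C[C@@]1(C)O[Si](CC)(CC)CC | intermediate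
15 | (12Z)-labda-12,14-diene-6α,8α-diol | C=C/C(C)=C\C[C@@H]1[C@@]2(C)CCCC(C)(C)[C@@H]2[C@@H](O)C[C@@]1(C)O | intermediate
16 | angelic acid ((2Z)-2-methylbut-2-enoic acid) | C/C=C(/C)C(=O)O | starting material
17 | (12Z)-8α-hydroxylabda-12,14-dien-6α-yl angelate | C=C/C(C)=C\C[C@@H]1[C@@]2(C)CCCC(C)(C)[C@@H]2[C@@H](OC(=O)/C(C)=C\C)C[C@@]1(C)O | target

**Step count and risk**
Total steps: 11. Longest linear sequence: 10 (steps 1, 2, 4–11 from β-cyclocitral); step 3 is a one-step branch.

Steps most likely to fail: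

1. Step 5. The [2,3] shift may give part of the (Z)-alkene, which leads to the C9 epimer. In the aqueous acid stage, elimination, closure to the cis-fused ring or water capture on the wrong face of C8 may compete.

2. Step 8. The α-iodo ylide may decompose before it reacts with the hindered aldehyde, or the Z/E selectivity may be poor. Fallback: from 12 a Z-selective Horner–Wadsworth–Emmons reaction with ethyl 2-(diphenoxyphosphoryl)propanoate (NaH, THF, −78 → 0 °C) gives ethyl (12Z)-6α,8α-bis(triethylsilyloxy)-15-norlabd-12-en-14-oate F1. i-Bu2AlH reduces it to (12Z)-6α,8α-bis(triethylsilyloxy)-15-norlabd-12-en-14-ol F2. MnO2 oxidises this to (12Z)-6α,8α-bis(triethylsilyloxy)-15-norlabd-12-en-14-al F3, and methylenation with Ph3P=CH2 (THF, −78 → 0 °C) returns to 14.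

3. Step 11. The angeloyl unit may isomerise to the tigloyl unit during activation, or acylation of the hindered equatorial C6 hydroxyl may be too slow. Fallback: from 15 the C6 hydroxyl is acylated with 2-[bis(2,2,2-trifluoroethoxy)phosphoryl]propanoic acid (N,N′-dicyclohexylcarbodiimide, DMAP, CH2Cl2) to (12Z)-8α-hydroxylabda-12,14-dien-6α-yl 2-[bis(2,2,2-trifluoroethoxy)phosphoryl]propanoate F4. A Still–Gennari olefination with acetaldehyde (KN(SiMe3)2, 18-crown-6, THF, −78 °C) then builds the (Z)-2-methylbut-2-enoate on the ester and returns to 17.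

**Further compounds**
F1 | step 8 | ethyl (12Z)-6α,8α-bis(triethylsilyloxy)-15-norlabd-12-en-14-oate | CCOC(=O)/C(C)=C\C[C@@H]1[C@@]2(C)CCCC(C)(C)[C@@H]2[C@@H](O[Si](CC)(CC)CC)C[C@@]1(C)O[Si](CC)(CC)CC
F2 | step 8 | (12Z)-6α,8α-bis(triethylsilyloxy)-15-norlabd-12-en-14-ol | OC/C(C)=C\C[C@@H]1[C@@]2(C)CCCC(C)(C)[C@@H]2[C@@H](O[Si](CC)(CC)CC)C[C@@]1(C)O[Si](CC)(CC)CC
F3 | step 8 | (12Z)-6α,8α-bis(triethylsilyloxy)-15-norlabd-12-en-14-al | O=C/C(C)=C\C[C@@H]1[C@@]2(C)CCCC(C)(C)[C@@H]2[C@@H](O[Si](CC)(CC)CC)C[C@@]1(C)O[Si](CC)(CC)CC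
F4 | step 11 | (12Z)-8α-hydroxylabda-12,14-dien-6α-yl 2-[bis(2,2,2-trifluoroethoxy)phosphoryl]propanoate | C=C/C(C)=C\C[C@@H]1[C@@]2(C)CCCC(C)(C)[C@@H]2[C@@H](OC(=O)C(C)P(=O)(OCC(F)(F)F)OCC(F)(F)F)C[C@@]1(C)O
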